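Meridianin F is cut at C7–C7a and C3a–C4. This removes the benzo carbons C4–C5(Br)–C6(Br)–C7 as one C4 piece at the oxidation level of 2,3-dibromosuccinaldehyde, bridging the adjacent pyrrole carbons C7a (α) and C3a (β).
What remains is a 3-(2-aminopyrimidin-4-yl)pyrrole. Its pyrimidine is cut at N1–C6 and N3–C4 back to a pyrrolyl enaminone and guanidine.
Forward order of rings: the pyrrole is purchased, the pyrimidine comes from enaminone/guanidine condensation, and the benzene ring comes from double Friedel–Crafts annulation with 3,4-dibromo-2,5-dimethoxytetrahydrofuran.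
The exocyclic NH2 passes through the annulation as a pivalamide, because a free primary amine would itself condense with the 1,4-dialdehyde equivalent to an N-pyrrolyl compound. The amide is hydrolysed last.
Stereochemistry: the target has no stereocentre. The stereocentres of the C4 reagent are erased on aromatisation, so it is used as a diastereomer mixture.

Key step: step 5

Assumption: the target is achiral, so the demand for a single enantiomer is met trivially.
Assumption: 3-acetyl-1-tosylpyrrole is taken as a catalogue compound. The sulfonyl group is wanted because DMF-DMA can N-methylate a free, acidic pyrrole N–H.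

Step 1
Reactants: 1 3-acetyl-1-tosylpyrrole
Product: 2 (E)-3-(dimethylamino)-1-(1-tosyl-1H-pyrrol-3-yl)prop-2-en-1-one
Conditions: DMF-DMA (3 equiv), DMF, 110 °C
Reagents that add atoms: N,N-dimethylformamide dimethyl acetal, COC(OC)N(C)C
Why: Amide-acetal condensation of a methyl ketone (enaminone formation) is the standard entry to 3-(dimethylamino)propenones, gives the E isomer for steric reasons, and is kept clean by the N-tosyl group, which blocks N-methylation.

Step 2
Reactants: 2 (E)-3-(dimethylamino)-1-(1-tosyl-1H-pyrrol-3-yl)prop-2-en-1-one; 3 guanidine hydrochloride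
Product: 5 4-(1H-pyrrol-3-yl)pyrimidin-2-amine, via N-tosyl aminopyrimidine 4 (not isolated)
Conditions: 3 (2 equiv), K2CO3 (3 equiv), 2-methoxyethanol, reflux
Reagents that add atoms: guanidine hydrochloride (3), NC(N)=N.Cl
Why: In this Bredereck-type pyrimidine synthesis guanidine adds to the enaminone β-carbon with loss of dimethylamine and cyclodehydrates onto the ketone, after which the hot carbonate medium cleaves the N-sulfonyl group from the acceptor-substituted pyrrole, as is usual for N-tosyl 3-acylazole enaminones.

Step 3
Reactants: 5 4-(1H-pyrrol-3-yl)pyrimidin-2-amine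
Product: 6 N-[4-(1H-pyrrol-3-yl)pyrimidin-2-yl]pivalamide
Conditions: PivCl (1.2 equiv), pyridine, 0 °C → rt
Reagents that add atoms: pivaloyl chloride, CC(C)(C)C(=O)Cl
Why: N-acylation in pyridine goes to the exocyclic amine because an undeprotonated pyrrole N–H is not nucleophilic and the bulky acyl group stops at the mono-amide, a selectivity familiar from 2-aminopyrrolo[2,3-d]pyrimidines.

Step 4
Reactants: 7 2,5-dimethoxy-2,5-dihydrofuran (cis/trans mixture); 8 bromine
Product: 9 3,4-dibromo-2,5-dimethoxytetrahydrofuran (racemic, 3,4-trans, mixed at the acetal carbons)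
Conditions: Br2 (1.0 equiv), CH2Cl2, −40 → 0 °C; aq NaHCO3 wash
Reagents that add atoms: bromine (8), BrBr
Why: Electrophilic anti addition of bromine through a bromonium ion to the only C=C bond sets C3 and C4 trans, leaves the acetals untouched at low temperature, and creates stereocentres that have no bearing on the later steps.

Step 5
Reactants: 6 N-[4-(1H-pyrrol-3-yl)pyrimidin-2-yl]pivalamide; 9 3,4-dibromo-2,5-dimethoxytetrahydrofuran
Product: 12 N-[4-(5,6-dibromo-1H-indol-3-yl)pyrimidin-2-yl]pivalamide, via tetrahydrofuranylpyrrole 10 (not isolated), via dihydroindol-4-ol 11 (not isolated)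
Conditions: 9 (1.5 equiv), TfOH (2.5 equiv), ClCH2CH2Cl–CF3CO2H, 0.02 M, 0 → 70 °C; aq NaHCO3
Reagents that add atoms: 3,4-dibromo-2,5-dimethoxytetrahydrofuran (9), COC1OC(OC)C(Br)C1Br
Why: Proposed new method: the strong acid ionises one acetal carbon of 9 to an α-bromo oxocarbenium ion, pyrrole C5 of 6 captures it (future C7–C7a bond, 10), the pyrrolylic C–O bond of 10 then opens to an azafulvenium ion that sheds the neighbouring CHBr proton while the hemiacetal end collapses to the aldehyde, pyrrole C4 attacks the protonated aldehyde (future C3a–C4 bond, 11), and ionisation of the C4 carbinol followed by loss of H5 aromatises the new ring to 12. The closest known reaction type is the acid-mediated benzannulation of pyrroles to indoles and of indoles to carbazoles with 2,5-dimethoxytetrahydrofuran or 1,4-diketones; untested are the two bromine atoms on the C4 unit, which slow acetal ionisation, and an N–H pyrrole that carries an acceptor. The single ring closed is the six-membered benzo ring, formed in a 6-exo-trig Friedel–Crafts hydroxyalkylation in which the C=O bond lies outside the forming ring. No stereocentre survives: those of 9, 10 and 11 are all destroyed, and because both eliminations run through cations (E1) no particular H/O geometry is required, so every diastereomer of 9 can converge on 12. Regioselectivity for C5 over C2 is secured by the (protonated) pyrimidinyl acceptor at C3, which is conjugated with C2 and shields it, the same bias that sends electrophiles to C5 of 3-acylpyrroles, and only the C5 adduct has a free β-carbon next to it for a six-membered closure, whereas a C2 adduct can merely revert by protodealkylation. Chemoselectivity rests on three points: the pivalamide retains only one N–H and so cannot enter a Clauson–Kaas pyrrole synthesis with 9, the pyrrole nitrogen is a vinylogous amide-type nitrogen that is not nucleophilic in acid (no indolizine closure), and water rather than HBr is lost because only the oxygen atoms are protonated, they sit on pyrrolylic carbons, and the medium offers neither base nor halophilic metal.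

Step 6
Reactants: 12 N-[4-(5,6-dibromo-1H-indol-3-yl)pyrimidin-2-yl]pivalamide
Product: 13 meridianin F, 4-(5,6-dibromo-1H-indol-3-yl)pyrimidin-2-amine
Conditions: 1 M aq NaOH, MeOH–THF, 50 °C; dilute HCl to pH 8
Reagents that add atoms: none
Why: Base hydrolysis of an amide works here under mild conditions because an N-acyl-2-aminopyrimidine is an activated amide with a weakly basic heteroarylamine as leaving group, while aryl bromides, indole and pyrimidine are inert to dilute hydroxide.

Compound list
1 | 3-acetyl-1-tosylpyrrole | CC(=O)c1ccn(S(=O)(=O)c2ccc(C)cc2)c1 | starting material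
2 | (E)-3-(dimethylamino)-1-(1-tosyl-1H-pyrrol-3-yl)prop-2-en-1-one | CN(C)/C=C/C(=O)c1ccn(S(=O)(=O)c2ccc(C)cc2)c1 | intermediate
3 | guanidine hydrochloride | NC(N)=N.Cl | starting material
4 | 4-(1-tosyl-1H-pyrrol-3-yl)pyrimidin-2-amine (not isolated) | Cc1ccc(S(=O)(=O)n2ccc(-c3ccnc(N)n3)c2)cc1 | intermediate
5 | 4-(1H-pyrrol-3-yl)pyrimidin-2-amine | Nc1nccc(-c2cc[nH]c2)n1 | intermediate
6 | N-[4-(1H-pyrrol-3-yl)pyrimidin-2-yl]pivalamide | CC(C)(C)C(=O)Nc1nccc(-c2cc[nH]c2)n1 | intermediate
7 | 2,5-dimethoxy-2,5-dihydrofuran (cis/trans mixture) | COC1C=CC(OC)O1 | starting material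
8 | bromine | BrBr | starting material
9 | 3,4-dibromo-2,5-dimethoxytetrahydrofuran (racemic, 3,4-trans, diastereomer mixture at C2/C5) | COC1OC(OC)C(Br)C1Br | intermediate
10 | N-{4-[5-(3,4-dibromo-5-methoxytetrahydrofuran-2-yl)-1H-pyrrol-3-yl]pyrimidin-2-yl}pivalamide (diastereomer mixture, not isolated) | CC(C)(C)C(=O)Nc1nccc(-c2c[nH]c(C3OC(OC)C(Br)C3Br)c2)n1 | intermediate
11 | N-[4-(5,6-dibromo-4-hydroxy-4,5-dihydro-1H-indol-3-yl)pyrimidin-2-yl]pivalamide (diastereomer mixture, not isolated) | CC(C)(C)C(=O)Nc1nccc(-c2c[nH]c3C=C(Br)C(Br)C(O)c23)n1 | intermediate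
12 | N-[4-(5,6-dibromo-1H-indol-3-yl)pyrimidin-2-yl]pivalamide | CC(C)(C)C(=O)Nc1nccc(-c2c[nH]c3cc(Br)c(Br)cc23)n1 | intermediate
13 | meridianin F (achiral) | Nc1nccc(-c2c[nH]c3cc(Br)c(Br)cc23)n1 | target

Total step count: 6
Longest linear sequence: 5 (steps 1, 2, 3, 5, 6). Step 4 is a one-step side branch.

Steps most likely to fail

Step 5.
- **Risk:** The brominated acetal may ionise too slowly for the acceptor-deactivated pyrrole. The reagent could then aromatise by double loss of methanol, or pyrrole units could be linked intermolecularly. Bromide could also ionise from the allylic position, so that HBr rather than water is lost in the last elimination.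
- **Fallback:** The benzannulation is given up and the dibrominated benzo ring is bought in. It sets out from guanidine hydrochloride 3, the only route compound kept, and uses only standard reaction types of 3-acylindoles.
- **Sequence:** Purchased 5,6-dibromo-1H-indole F1 is acetylated at C3 (AcCl, SnCl4, CH2Cl2) to 1-(5,6-dibromo-1H-indol-3-yl)ethanone F2. N-sulfonylation (TsCl, Et3N, DMAP) gives 1-(5,6-dibromo-1-tosyl-1H-indol-3-yl)ethanone F3. Condensation with DMF-DMA gives (E)-1-(5,6-dibromo-1-tosyl-1H-indol-3-yl)-3-(dimethylamino)prop-2-en-1-one F4. Heating F4 with 3 and K2CO3 in 2-methoxyethanol forms 4-(5,6-dibromo-1-tosyl-1H-indol-3-yl)pyrimidin-2-amine F5, which is detosylated in the same flask. The route is rejoined at 13.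

Step 4.
- **Risk:** Traces of HBr from substitution side reactions may start acetal cleavage and elimination of HBr or methanol while the dibromide is concentrated or stored. The reagent would then not reach step 5 intact.
- **Fallback:** The cyclic reagent is replaced by an open-chain one, setting out from 7.
- **Sequence:** Acid-catalysed methanolysis with removal of water opens the ring of 7 to 1,1,4,4-tetramethoxybut-2-ene F6, whose E isomer is also a catalogue compound. Bromine 8 adds to its C=C bond to give 2,3-dibromo-1,1,4,4-tetramethoxybutane F7. F7 takes the place of 9 in step 5 under the same acid conditions and comes back to the route at 12.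

Step 3.
- **Risk:** Acylation of the weakly nucleophilic amino group may be sluggish, with competing acylation at the pyrrole nitrogen and a mixture of acylation states.
- **Fallback:** Selective acylation is replaced by exhaustive acylation and trimming, setting out from 5.
- **Sequence:** NaH and excess PivCl in THF acylate both nitrogen atoms to N-[4-(1-pivaloyl-1H-pyrrol-3-yl)pyrimidin-2-yl]pivalamide F8. Catalytic NaOMe in MeOH at room temperature then removes only the N-acylpyrrole group, an activated amide, while the pivalamide is shielded as its anion. The route is rejoined at 6.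

Further compounds
F1 | step 5 | 5,6-dibromo-1H-indole (purchased) | Brc1cc2cc[nH]c2cc1Br
F2 | step 5 | 1-(5,6-dibromo-1H-indol-3-yl)ethanone | CC(=O)c1c[nH]c2cc(Br)c(Br)cc12
F3 | step 5 | 1-(5,6-dibromo-1-tosyl-1H-indol-3-yl)ethanone | CC(=O)c1cn(S(=O)(=O)c2ccc(C)cc2)c2cc(Br)c(Br)cc12
F4 | step 5 | (E)-1-(5,6-dibromo-1-tosyl-1H-indol-3-yl)-3-(dimethylamino)prop-2-en-1-one | CN(C)/C=C/C(=O)c1cn(S(=O)(=O)c2ccc(C)cc2)c2cc(Br)c(Br)cc12
F5 | step 5 | 4-(5,6-dibromo-1-tosyl-1H-indol-3-yl)pyrimidin-2-amine | Cc1ccc(S(=O)(=O)n2cc(-c3ccnc(N)n3)c3cc(Br)c(Br)cc32)cc1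
F6 | step 4 | 1,1,4,4-tetramethoxybut-2-ene (E/Z mixture) | COC(OC)C=CC(OC)OC
F7 | step 4 | 2,3-dibromo-1,1,4,4-tetramethoxybutane (diastereomer mixture) | COC(OC)C(Br)C(Br)C(OC)OC
F8 | step 3 | N-[4-(1-pivaloyl-1H-pyrrol-3-yl)pyrimidin-2-yl]pivalamide | CC(C)(C)C(=O)Nc1nccc(-c2ccn(C(=O)C(C)(C)C)c2)n1
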